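One unit of charged E is my yardstick: I count E and Q as fractions of it.

| flask | E | Z | remark | time |
|---|---|---|---|---|
| south-west | 0.44 M | 0.90 M | run made earlier |  |
| south-east | 1.9 M | 0.90 M | run made earlier |  |
| Friday's | 0.60 M | 0.900 M |  | 4.0 d |
| Thursday's | 1.0 M | 0.900 M |  | 4.0 d |
| Tuesday's | 1.5 M | 0.900 M |  | 4.0 d |
| Monday's | 2.5 M | 0.900 M |  | 4.0 d |

- south-west (time / d: Q / %, E / %): 0.208: 5.7, 76.1; 0.333: 11.6, 65.7; 0.500: 17.2, 55.7; 0.833: 26.8, 39.7; 1.25: 32.0, 27.1; 1.67: 32.8, 19.4; 3.00: 26.5, 7.3
- south-east (time / d: Q / %, E / %): 0.417: 11.1, 69.9; 0.833: 17.1, 61.7; 1.25: 18.0, 58.1; 1.67: 16.5, 56.0; 2.08: 15.6, 55.1; 2.50: 13.4, 54.8; 3.00: 11.2, 54.7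

(standard deviation of a reading: 0.5 percentage points)

* [Q] at the end for Friday's, Thursday's, Tuesday's, Monday's, in this order
* the course of these numbers from the first flask to the last (hardly changes / falls, then rises / falls all the way / rises, then falls / rises all the way)

- "hardly changes" means that all values lie within two and a half points (for a concentration: within two and a half percent of the largest)

I build Monday's flask one process at a time, and I start from its end state. First I take the main step by itself, E with Z into Q. In the south-east run, E reads 55.1% at 2.08 d and 54.7% at 3.00 d, a change within the scatter. The E reacted there is 45.3% of its charge. That makes 0.956 of E for each unit of Z charged, nearly all of a one-to-one share. I call this the cap and take Z as the limiting reagent. With Monday's charge, the cap lets 0.344 react, and in this first picture Q reads the same.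

Second, I add what stands between reacted E and Q. At 3.00 d, the south-east run holds Q at 11.2%, so 0.247 of the reacted E stands as Q at that moment. That cuts Monday's number to 0.0850.

Third, I add the fading of Q. From 2.08 d to 3.00 d, south-east Q falls from 15.6% to 11.2%, a first-order reading of 0.360 d⁻¹. Carried on to 4.0 d, this gives the kept share, Q standing over E reacted at the asked time, of 0.172. Monday's charges more E than the south-east run, so I expect its Z to go at least as early, and I carry the share over.

My Monday's Q is therefore 0.0594 of the charge, or 0.148 M. For Tuesday's, the cap gives 0.574 reacted and the same share gives 0.148 M. For Friday's, the cap of 1.43 exceeds the charge, and the share on the whole charge gives 0.103 M. Tuesday's and Friday's charge less E than Monday's, so I expect them to react later and their Q to be younger, and I set them higher. I commit to a row that rises, then falls.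

The forecast gives 0.116 M, 0.162 M, 0.167 M and 0.155 M, with the course "rises, then falls", on the ground that “faster reaction gives Q longer to decay”. Its Monday's value is higher than mine.

The flasks give 0.121 M, 0.166 M, 0.165 M and 0.148 M, so the course is "rises, then falls", and the row turns at 1.2 M of E.

    Q → G (k = 0.0150 h⁻¹)
    E + Z → L (k = 0.0380 M⁻¹ h⁻¹)
    E + Z → X (k = 0.0260 M⁻¹ h⁻¹)
    X → J (k = 0.120 h⁻¹)
    L → Q (k = 0.220 h⁻¹)
    Z + X → D (k = 0.0480 M⁻¹ h⁻¹)

At 4.00 d, Monday's holds Q at 5.94% and E at 65.1%, a kept share of 0.170 against my 0.172. Tuesday's has reacted 57.1% of its E, where the cap gave 57.4%, and its Q stands at 11.0%, so its kept share is higher than 0.172, at 0.192.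

The earlier runs and the new flask are simulated for substances that don't exist; scatter was added.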